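**Retrosynthetic overview**
1. Target 43 ⇐ BCl3 unmasking (two aryl methyl ethers, one MOM ether) ⇐ oxidative demethylation to the quinone ⇐ MnO2 oxidation of a macrocyclic C11 carbinol.
2. The 23-membered ring is closed last, not at the amide but at the hindered aryl-ketone carbon: Nozaki–Hiyama–Kishi C11–C12 closure of an aryl aldehyde onto a (Z)-alkenyl iodide, so the labile (Z)-enone only ever exists inside the ring.
3. Seco compound ⇐ diene–ene cross-metathesis (C18=C19) of chain fragment D with aryl dienamide fragment B; the N–aryl bond comes from copper-catalysed amidation of an aryl bromide, which avoids an amino aldehyde.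
4. Naphthalene (fragment A) ⇐ Brassard-type Diels–Alder of 2,6-dibromobenzoquinone with a 1,3-bis(silyloxy)diene (benzenoid ring B formed first), reductive methylation, C5 formylation.
5. Fragment D ⇐ δ-lactone (second ring) by Evans syn-aldol/lactonization with a (Z)-iodopentenoyl imide (fragment C); C20–C26 by three Brown anti-crotylations from (R)-Roche ester. Ring order: ring B → δ-lactone → macrocycle → quinone oxidation state.

Assumption: rifamycin-type locants are used (C15 amide carbonyl to C29, lactone carbonyl C34a, naphthalene C1–C8), and 2,6-dibromo-1,4-benzoquinone, phosphonate 11, aldehyde 15 and both enantiomers of Ipc2BOMe are taken as catalogue items.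

**Fragment A (naphthalene aldehyde)**

Step 1
Reactants: 1 methyl 2-methyl-3-oxobutanoate
Product: 2 methyl 2-methyl-3-(trimethylsilyloxy)but-2-enoate
Conditions: Me3SiCl, Et3N, hexane, rt
Reagents that add atoms: chlorotrimethylsilane C[Si](C)(C)Cl
Why: O-silylation of the β-keto ester enol (silyl enol ether formation) gives the enoate needed for the Chan-type diene.

Step 2
Reactants: 2 methyl 2-methyl-3-(trimethylsilyloxy)but-2-enoate
Product: 3 1-methoxy-2-methyl-1,3-bis(trimethylsilyloxy)buta-1,3-diene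
Conditions: LiN(i-Pr)2, THF, −78 °C; Me3SiCl, −78 °C → rt
Reagents that add atoms: chlorotrimethylsilane C[Si](C)(C)Cl
Why: γ-Deprotonation and O-silylation of the ester dienolate gives the Chan–Brassard vinylketene acetal (silyl ketene acetal formation).

Step 3
Reactants: 3 1-methoxy-2-methyl-1,3-bis(trimethylsilyloxy)buta-1,3-diene; 4 2,6-dibromo-1,4-benzoquinone
Product: 6 2-bromo-6,8-dihydroxy-7-methylnaphthalene-1,4-dione, via Diels–Alder cycloadduct 5 (not isolated)
Conditions: CH2Cl2, −40 °C → rt; then 1 M HCl, THF, rt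
Reagents that add atoms: none
Why: Brassard-type Diels–Alder annulation in which the nucleophilic CH2 terminus of the diene adds to the unsubstituted quinone carbon and the ketene-acetal carbon to the brominated one, so that loss of HBr, MeOH and the silyl groups aromatizes ring B with the remaining bromine next to the carbonyl that is peri to the new C8 hydroxyl.

Step 4
Reactants: 6 2-bromo-6,8-dihydroxy-7-methylnaphthalene-1,4-dione
Product: 8 2-bromo-1,4,6,8-tetramethoxy-7-methylnaphthalene, via hydroquinone 7 (not isolated)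
Conditions: Na2S2O4, EtOAc/H2O, rt; then Me2SO4, K2CO3, acetone, reflux (N2)
Reagents that add atoms: dimethyl sulfate COS(=O)(=O)OC
Why: Reductive methylation (dithionite reduction, then Williamson O-methylation of all four phenols) masks the quinone and both phenols for the organometallic steps.

Step 5
Reactants: 8 2-bromo-1,4,6,8-tetramethoxy-7-methylnaphthalene
Product: 9 6-bromo-2,4,5,8-tetramethoxy-3-methylnaphthalene-1-carbaldehyde (fragment A)
Conditions: Cl2CHOMe, TiCl4, CH2Cl2, −78 → 0 °C; H2O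
Reagents that add atoms: dichloromethyl methyl ether COC(Cl)Cl; water O
Why: Rieche formylation (Friedel–Crafts type) goes to C5, the only free position both ortho and para to methoxy groups, whereas C3 is flanked by bromine and activated by one methoxy only.

**Fragment B (aryl dienamide)**

Step 6
Reactants: 10 acrolein; 11 ethyl 2-[bis(2,2,2-trifluoroethoxy)phosphoryl]propanoate
Product: 12 ethyl (Z)-2-methylpenta-2,4-dienoate
Conditions: KN(SiMe3)2, 18-crown-6, THF, −78 °C
Reagents that add atoms: none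
Why: Still–Gennari olefination gives the kinetic (Z)-trisubstituted enoate and so fixes the C16=C17 geometry.

Step 7
Reactants: 12 ethyl (Z)-2-methylpenta-2,4-dienoate
Product: 13 (Z)-2-methylpenta-2,4-dienamide
Conditions: Me3Al, NH4Cl, toluene, 0 → 50 °C
Reagents that add atoms: ammonium chloride [NH4+].[Cl-]
Why: Weinreb-type aluminium amide aminolysis converts the ester directly into the primary amide, and the α-methyl group disfavours conjugate addition so the Z geometry is kept.

Step 8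
Reactants: 9 6-bromo-2,4,5,8-tetramethoxy-3-methylnaphthalene-1-carbaldehyde; 13 (Z)-2-methylpenta-2,4-dienamide
Product: 14 (Z)-N-(5-formyl-1,4,6,8-tetramethoxy-7-methylnaphthalen-2-yl)-2-methylpenta-2,4-dienamide (fragment B)
Conditions: CuI (10 mol%), trans-N,N'-dimethylcyclohexane-1,2-diamine (20 mol%), K2CO3, toluene, 100 °C
Reagents that add atoms: none
Why: Goldberg–Buchwald amidation with monovalent copper forms the N–aryl bond from the aryl bromide, tolerates the non-enolizable aldehyde and, unlike palladium, does not engage the diene in Heck chemistry.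

**Fragment C (acyl oxazolidinone)**

Step 9
Reactants: 15 3-[(tert-butyldimethylsilyl)oxy]propanal
Product: 16 tert-butyl{[(Z)-4-iodopent-3-en-1-yl]oxy}dimethylsilane
Conditions: EtPPh3I, n-BuLi, THF, 0 °C; I2, −78 °C; NaN(SiMe3)2, −78 → −20 °C; then 15, −78 °C → rt
Reagents that add atoms: (1-iodoethylidene)triphenylphosphorane CC(I)=P(c1ccccc1)(c1ccccc1)c1ccccc1, made in the flask from ethyltriphenylphosphonium iodide CC[P+](c1ccccc1)(c1ccccc1)c1ccccc1.[I-] and iodine II
Why: Stork–Zhao Wittig olefination with the α-iodo ylide gives the (Z)-2-iodoalk-2-ene (iodine cis to the chain), which later becomes the C12=C29 geometry.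

Step 10
Reactants: 16 tert-butyl{[(Z)-4-iodopent-3-en-1-yl]oxy}dimethylsilane
Product: 18 (Z)-4-iodopent-3-enoic acid, via (Z)-4-iodopent-3-en-1-ol 17 (not isolated)
Conditions: CrO3, H2SO4, acetone/H2O, 0 °C
Reagents that add atoms: water O
Why: Jones oxidation cleaves the silyl ether under the acidic conditions and oxidizes the homoallylic primary alcohol to the β,γ-unsaturated acid fast enough that the double bond does not move.

Step 11
Reactants: 18 (Z)-4-iodopent-3-enoic acid; 19 (R)-4-benzyloxazolidin-2-one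
Product: 21 (R)-4-benzyl-3-[(Z)-4-iodopent-3-enoyl]oxazolidin-2-one (fragment C), via mixed pivalic anhydride 20 (not isolated)
Conditions: t-BuCOCl, Et3N, THF, −20 °C; then 19, LiCl, rt
Reagents that add atoms: none
Why: N-Acylation of the Evans auxiliary through the mixed anhydride (LiCl-assisted) is mild enough to keep the β,γ-olefin out of conjugation.

**Fragment D (chain with δ-lactone)**

Step 12
Reactants: 22 methyl (R)-3-hydroxy-2-methylpropanoate
Product: 23 methyl (R)-3-[(tert-butyldimethylsilyl)oxy]-2-methylpropanoate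
Conditions: t-BuMe2SiCl, imidazole, CH2Cl2, rt
Reagents that add atoms: tert-butyldimethylsilyl chloride CC(C)(C)[Si](C)(C)Cl
Why: Silyl ether protection of the primary alcohol, with C22 taken from the chiral pool.

Step 13
Reactants: 23 methyl (R)-3-[(tert-butyldimethylsilyl)oxy]-2-methylpropanoate
Product: 24 (R)-3-[(tert-butyldimethylsilyl)oxy]-2-methylpropanal
Conditions: i-Bu2AlH, CH2Cl2, −78 °C; aq. KNaC4H4O6
Reagents that add atoms: none
Why: Partial ester reduction stops at the aldehyde through the stable tetrahedral aluminate at −78 °C and the aldehyde is used at once so C22 does not epimerize.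

Step 14
Reactants: 24 (R)-3-[(tert-butyldimethylsilyl)oxy]-2-methylpropanal
Product: 25 (2R,3R,4R)-1-[(tert-butyldimethylsilyl)oxy]-2,4-dimethylhex-5-en-3-ol
Conditions: trans-2-butene, KOt-Bu, n-BuLi, THF, −78 → −45 °C; (+)-Ipc2BOMe, −78 °C; BF3·OEt2; 24, −78 °C; NaBO3·4H2O, THF/H2O, rt
Reagents that add atoms: (E)-but-2-enyl-diisopinocampheylborane C/C=C/CB([C@H]1C[C@H]2C[C@@H]([C@@H]1C)C2(C)C)[C@H]1C[C@H]2C[C@@H]([C@@H]1C)C2(C)C, made in the flask from trans-2-butene C/C=C/C
Why: Brown crotylboration through a chair Zimmerman–Traxler transition state gives the anti C23/C24 pair from the (E)-crotyl unit, and the (−)-α-pinene-derived reagent and the Felkin–Anh bias of C22 both favour re-face attack (matched), setting 23R and 24R (3R,4R in 25).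

Step 15
Reactants: 25 (2R,3R,4R)-1-[(tert-butyldimethylsilyl)oxy]-2,4-dimethylhex-5-en-3-ol
Product: 26 tert-butyl{[(2R,3R,4R)-3-(methoxymethoxy)-2,4-dimethylhex-5-en-1-yl]oxy}dimethylsilane
Conditions: MeOCH2Cl, i-Pr2NEt, CH2Cl2, 0 °C → rt
Reagents that add atoms: chloromethyl methyl ether COCCl
Why: Acetal protection of the C23 hydroxyl by O-alkylation gives an ether that survives fluoride, oxidants and organometallics and is removed by BCl3 in the last step.

Step 16
Reactants: 26 tert-butyl{[(2R,3R,4R)-3-(methoxymethoxy)-2,4-dimethylhex-5-en-1-yl]oxy}dimethylsilane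
Product: 28 (2S,3S,4R)-5-[(tert-butyldimethylsilyl)oxy]-3-(methoxymethoxy)-2,4-dimethylpentanal, via ozonide 27 (not isolated)
Conditions: O3, CH2Cl2, −78 °C; PPh3, −78 °C → rt
Reagents that add atoms: ozone [O-][O+]=O
Why: Ozonolysis with reductive work-up cleaves the terminal alkene to the C25 aldehyde without touching the stereocentres.

Step 17
Reactants: 28 (2S,3S,4R)-5-[(tert-butyldimethylsilyl)oxy]-3-(methoxymethoxy)-2,4-dimethylpentanal
Product: 29 (3S,4S,5R,6S,7R)-8-[(tert-butyldimethylsilyl)oxy]-6-(methoxymethoxy)-3,5,7-trimethyloct-1-en-4-ol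
Conditions: trans-2-butene, KOt-Bu, n-BuLi, THF, −78 → −45 °C; (−)-Ipc2BOMe, −78 °C; BF3·OEt2; 28, −78 °C; NaBO3·4H2O, THF/H2O, rt
Reagents that add atoms: (E)-but-2-enyl-diisopinocampheylborane C/C=C/CB([C@@H]1C[C@@H]2C[C@H]([C@H]1C)C2(C)C)[C@@H]1C[C@@H]2C[C@H]([C@H]1C)C2(C)C, made in the flask from trans-2-butene C/C=C/C
Why: Second Brown crotylboration, now with the (+)-α-pinene-derived reagent for si-face attack, again matched with Felkin–Anh control by C24, gives the anti C25/C26 pair (4S,3S in 29).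

Step 18
Reactants: 29 (3S,4S,5R,6S,7R)-8-[(tert-butyldimethylsilyl)oxy]-6-(methoxymethoxy)-3,5,7-trimethyloct-1-en-4-ol
Product: 30 (3S,4S,5S,6S,7R)-8-[(tert-butyldimethylsilyl)oxy]-6-(methoxymethoxy)-3,5,7-trimethyl-4-[(triethylsilyl)oxy]oct-1-ene
Conditions: Et3SiOTf, 2,6-lutidine, CH2Cl2, −78 °C
Reagents that add atoms: triethylsilyl trifluoromethanesulfonate CC[Si](CC)(CC)OS(=O)(=O)C(F)(F)F
Why: Silylation of the hindered C25 hydroxyl with a labile triethylsilyl group that is removed later to trigger lactonization.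

Step 19
Reactants: 30 (3S,4S,5S,6S,7R)-8-[(tert-butyldimethylsilyl)oxy]-6-(methoxymethoxy)-3,5,7-trimethyl-4-[(triethylsilyl)oxy]oct-1-ene
Product: 32 (2R,3R,4S,5S,6R)-7-[(tert-butyldimethylsilyl)oxy]-5-(methoxymethoxy)-2,4,6-trimethyl-3-[(triethylsilyl)oxy]heptanal, via ozonide 31 (not isolated)
Conditions: O3, CH2Cl2, −78 °C; PPh3, −78 °C → rt
Reagents that add atoms: ozone [O-][O+]=O
Why: Ozonolysis with reductive work-up gives the C27 aldehyde for the aldol.

Step 20
Reactants: 32 (2R,3R,4S,5S,6R)-7-[(tert-butyldimethylsilyl)oxy]-5-(methoxymethoxy)-2,4,6-trimethyl-3-[(triethylsilyl)oxy]heptanal; 21 (R)-4-benzyl-3-[(Z)-4-iodopent-3-enoyl]oxazolidin-2-one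
Product: 34 (R)-4-benzyl-3-[(2R,3S,4S,5S,6S,7S,8R)-9-(tert-butyldimethylsilyloxy)-3-hydroxy-2-[(Z)-2-iodoprop-1-enyl]-7-(methoxymethoxy)-4,6,8-trimethyl-5-(triethylsilyloxy)nonanoyl]oxazolidin-2-one, via dibutylboron enolate 33 (not isolated)
Conditions: 21, n-Bu2BOTf, Et3N, CH2Cl2, −78 → 0 °C; 32, −78 → 0 °C; pH 7 buffer, MeOH, H2O2
Reagents that add atoms: none
Why: Evans syn-aldol in which the (Z)-boron dienolate reacts at its α-carbon through a Zimmerman–Traxler chair with the auxiliary benzyl group shielding one face, giving the syn C27/C28 pair (27S,28R) under reagent control while the alkenyl iodide keeps its geometry.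

Step 21
Reactants: 34 syn-aldol imide
Product: 36 (3R,4S,5S,6S)-4-hydroxy-6-[(2S,3S,4R)-5-hydroxy-3-(methoxymethoxy)-4-methylpentan-2-yl]-3-[(Z)-2-iodoprop-1-enyl]-5-methyloxan-2-one, via hydroxy imide 35 (not isolated)
Conditions: HF·pyridine, pyridine, THF, 0 °C → rt
Reagents that add atoms: none
Why: Desilylation frees the C25 and C21 hydroxyls and the δ-hydroxy imide lactonizes by acyl transfer with release of the auxiliary, giving the δ-lactone with all four substituents equatorial (no stereocentre is touched, and C28 is in its thermodynamically preferred configuration).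

Step 22
Reactants: 36 δ-lactone diol
Product: 37 (2S,3R,4S)-4-[(2S,3S,4S,5R)-4-hydroxy-5-[(Z)-2-iodoprop-1-enyl]-3-methyl-6-oxooxan-2-yl]-3-(methoxymethoxy)-2-methylpentanal
Conditions: TEMPO (20 mol%), PhI(OAc)2, CH2Cl2, rt
Reagents that add atoms: none
Why: Oxoammonium (TEMPO) oxidation is selective for the primary C21 alcohol over the secondary C27 alcohol and is neutral enough for the β-hydroxy lactone.

Step 23
Reactants: 37 δ-lactone aldehyde
Product: 38 (3R,4S,5S,6S)-4-hydroxy-6-[(2S,3S,4R,5R,6R)-5-hydroxy-3-(methoxymethoxy)-4,6-dimethyloct-7-en-2-yl]-3-[(Z)-2-iodoprop-1-enyl]-5-methyloxan-2-one (fragment D)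
Conditions: trans-2-butene, KOt-Bu, n-BuLi, THF, −78 → −45 °C; (+)-Ipc2BOMe, −78 °C; BF3·OEt2; 37, −78 °C; NaBO3·4H2O, THF/H2O, rt
Reagents that add atoms: (E)-but-2-enyl-diisopinocampheylborane C/C=C/CB([C@H]1C[C@H]2C[C@@H]([C@@H]1C)C2(C)C)[C@H]1C[C@H]2C[C@@H]([C@@H]1C)C2(C)C, made in the flask from trans-2-butene C/C=C/C
Why: Third Brown crotylboration, where the (E)-crotyl unit gives the anti C20/C21 pair and the (−)-α-pinene-derived reagent overrides the Felkin bias of C22 (mismatched, reagent-controlled) to give the anti,anti triad (20R,21R); the borane attacks only the aldehyde, leaving lactone and alkenyl iodide intact.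

**Endgame**

Step 24
Reactants: 38 fragment D; 14 fragment B
Product: 39 (2Z,4E,6R,7R,8R,9S,10S)-N-(5-formyl-1,4,6,8-tetramethoxy-7-methylnaphthalen-2-yl)-7-hydroxy-10-[(2S,3S,4S,5R)-4-hydroxy-5-[(Z)-2-iodoprop-1-enyl]-3-methyl-6-oxooxan-2-yl]-9-(methoxymethoxy)-2,6,8-trimethylundeca-2,4-dienamide
Conditions: second-generation Hoveyda–Grubbs catalyst RuCl2(H2IMes)(=CH-C6H4-2-Oi-Pr) (10 mol%), 14 (2 equiv), CH2Cl2, 40 °C
Reagents that add atoms: none
Why: Diene–ene olefin cross-metathesis engages only the two terminal vinyl groups (the trisubstituted alkenyl iodide and the α-methyl acrylamide olefin are inert) and gives the (E)-C18=C19 bond under thermodynamic control with the preset 16Z geometry untouched.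

Step 25
Reactants: 39 seco aldehyde
Product: 40 macrocyclic C11 carbinol (23-membered ring; mixture of C11 epimers)
Conditions: CrCl2 (15 equiv), NiCl2 (0.1 equiv), DMSO/THF, rt, 2 mM, slow addition
Reagents that add atoms: none
Why: Nozaki–Hiyama–Kishi macrocyclization, in which zerovalent nickel inserts into the alkenyl iodide with retention, transmetalation gives an alkenyl species of trivalent chromium, and this adds only to the aldehyde while tolerating free hydroxyls, lactone, amide and diene; the C11 configuration is irrelevant.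

Step 26
Reactants: 40 macrocyclic C11 carbinol
Product: 41 macrocyclic aryl ketone (1,4,6,8-tetramethoxynaphthalene form)
Conditions: MnO2, CH2Cl2, rt
Reagents that add atoms: none
Why: MnO2 oxidizes only the doubly activated (benzylic and allylic) C11 alcohol, leaving the C21 and C27 alcohols, and the (Z)-enone is created inside the ring where it cannot isomerize.

Step 27
Reactants: 41 macrocyclic aryl ketone
Product: 42 6,8-di-O-methyl-23-O-(methoxymethyl) ether of the target quinone
Conditions: (NH4)2Ce(NO3)6, MeCN/H2O, 0 °C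
Reagents that add atoms: water O
Why: Oxidative demethylation by tetravalent cerium converts the para-dimethoxy ring A into the 1,4-quinone, while the meta-dimethoxy ring B cannot form a quinone and stays intact.

Step 28
Reactants: 42 protected quinone
Product: 43 target CNP0507423.4
Conditions: BCl3, CH2Cl2, −78 → −20 °C; MeOH, aq. NaHCO3
Reagents that add atoms: none
Why: Chelation-assisted BCl3 ether cleavage removes the C8 methyl (peri to the C1 carbonyl) and the C6 methyl (ortho to the C11 ketone) and also cleaves the MOM acetal at C23, at a temperature the lactone, dienamide and enone survive.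

**Compound list**
1 | methyl 2-methyl-3-oxobutanoate | COC(=O)C(C)C(C)=O | starting material
2 | methyl 2-methyl-3-(trimethylsilyloxy)but-2-enoate (E/Z mixture) | COC(=O)C(C)=C(C)O[Si](C)(C)C | intermediate
3 | 1-methoxy-2-methyl-1,3-bis(trimethylsilyloxy)buta-1,3-diene | COC(O[Si](C)(C)C)=C(C)C(=C)O[Si](C)(C)C | intermediate
4 | 2,6-dibromo-1,4-benzoquinone | O=C1C=C(Br)C(=O)C(Br)=C1 | starting material
5 | Diels–Alder cycloadduct (racemic, cis-fused; destroyed on aromatization) | O=C1C=C(Br)C(=O)C2(Br)C1CC(O[Si](C)(C)C)=C(C)C2(OC)O[Si](C)(C)C | intermediate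
6 | 2-bromo-6,8-dihydroxy-7-methylnaphthalene-1,4-dione | O=C1C=C(Br)C(=O)c2c(O)c(C)c(O)cc12 | intermediate
7 | 2-bromo-7-methylnaphthalene-1,4,6,8-tetrol | Oc1cc(Br)c(O)c2c(O)c(C)c(O)cc12 | intermediate
8 | 2-bromo-1,4,6,8-tetramethoxy-7-methylnaphthalene | COc1cc(Br)c(OC)c2c(OC)c(C)c(OC)cc12 | intermediate
9 | 6-bromo-2,4,5,8-tetramethoxy-3-methylnaphthalene-1-carbaldehyde (fragment A) | COc1cc(Br)c(OC)c2c(OC)c(C)c(OC)c(C=O)c12 | intermediate
10 | acrolein | C=CC=O | starting material
11 | ethyl 2-[bis(2,2,2-trifluoroethoxy)phosphoryl]propanoate | CCOC(=O)C(C)P(=O)(OCC(F)(F)F)OCC(F)(F)F | starting material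
12 | ethyl (Z)-2-methylpenta-2,4-dienoate | C=C/C=C(/C)C(=O)OCC | intermediate
13 | (Z)-2-methylpenta-2,4-dienamide | C=C/C=C(/C)C(N)=O | intermediate
14 | (Z)-N-(5-formyl-1,4,6,8-tetramethoxy-7-methylnaphthalen-2-yl)-2-methylpenta-2,4-dienamide (fragment B) | C=C/C=C(/C)C(=O)Nc1cc(OC)c2c(C=O)c(OC)c(C)c(OC)c2c1OC | intermediate
15 | 3-[(tert-butyldimethylsilyl)oxy]propanal | CC(C)(C)[Si](C)(C)OCCC=O | starting material
16 | tert-butyl{[(Z)-4-iodopent-3-en-1-yl]oxy}dimethylsilane | CC(C)(C)[Si](C)(C)OCC/C=C(/C)I | intermediate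
17 | (Z)-4-iodopent-3-en-1-ol | OCC/C=C(/C)I | intermediate
18 | (Z)-4-iodopent-3-enoic acid | OC(=O)C/C=C(/C)I | intermediate
19 | (R)-4-benzyloxazolidin-2-one | O=C1N[C@H](Cc2ccccc2)CO1 | starting material
20 | (Z)-4-iodopent-3-enoic pivalic anhydride | CC(C)(C)C(=O)OC(=O)C/C=C(/C)I | intermediate
21 | (R)-4-benzyl-3-[(Z)-4-iodopent-3-enoyl]oxazolidin-2-one (fragment C) | O=C(C/C=C(/C)I)N1[C@H](Cc2ccccc2)COC1=O | intermediate
22 | methyl (R)-3-hydroxy-2-methylpropanoate | OC[C@@H](C)C(=O)OC | starting material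
23 | methyl (R)-3-[(tert-butyldimethylsilyl)oxy]-2-methylpropanoate | CC(C)(C)[Si](C)(C)OC[C@@H](C)C(=O)OC | intermediate
24 | (R)-3-[(tert-butyldimethylsilyl)oxy]-2-methylpropanal | CC(C)(C)[Si](C)(C)OC[C@@H](C)C=O | intermediate
25 | (2R,3R,4R)-1-[(tert-butyldimethylsilyl)oxy]-2,4-dimethylhex-5-en-3-ol | CC(C)(C)[Si](C)(C)OC[C@@H](C)[C@H](O)[C@H](C)C=C | intermediate
26 | tert-butyl{[(2R,3R,4R)-3-(methoxymethoxy)-2,4-dimethylhex-5-en-1-yl]oxy}dimethylsilane | CC(C)(C)[Si](C)(C)OC[C@@H](C)[C@H](OCOC)[C@H](C)C=C | intermediate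
27 | ozonide (1,2,4-trioxolane) of 26, epimers at the ring carbon | CC(C)(C)[Si](C)(C)OC[C@@H](C)[C@H](OCOC)[C@H](C)C1OCOO1 | intermediate
28 | (2S,3S,4R)-5-[(tert-butyldimethylsilyl)oxy]-3-(methoxymethoxy)-2,4-dimethylpentanal | CC(C)(C)[Si](C)(C)OC[C@@H](C)[C@H](OCOC)[C@H](C)C=O | intermediate
29 | (3S,4S,5R,6S,7R)-8-[(tert-butyldimethylsilyl)oxy]-6-(methoxymethoxy)-3,5,7-trimethyloct-1-en-4-ol | CC(C)(C)[Si](C)(C)OC[C@@H](C)[C@H](OCOC)[C@H](C)[C@@H](O)[C@@H](C)C=C | intermediate
30 | (3S,4S,5S,6S,7R)-8-[(tert-butyldimethylsilyl)oxy]-6-(methoxymethoxy)-3,5,7-trimethyl-4-[(triethylsilyl)oxy]oct-1-ene | CC(C)(C)[Si](C)(C)OC[C@@H](C)[C@H](OCOC)[C@H](C)[C@@H](O[Si](CC)(CC)CC)[C@@H](C)C=C | intermediate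
31 | ozonide (1,2,4-trioxolane) of 30, epimers at the ring carbon | CC(C)(C)[Si](C)(C)OC[C@@H](C)[C@H](OCOC)[C@H](C)[C@@H](O[Si](CC)(CC)CC)[C@@H](C)C1OCOO1 | intermediate
32 | (2R,3R,4S,5S,6R)-7-[(tert-butyldimethylsilyl)oxy]-5-(methoxymethoxy)-2,4,6-trimethyl-3-[(triethylsilyl)oxy]heptanal | CC(C)(C)[Si](C)(C)OC[C@@H](C)[C@H](OCOC)[C@H](C)[C@@H](O[Si](CC)(CC)CC)[C@@H](C)C=O | intermediate
33 | dibutylboron (Z)-enolate of 21 | CCCCB(CCCC)O/C(=C\C=C(\C)I)N1[C@H](Cc2ccccc2)COC1=O | intermediate
34 | (R)-4-benzyl-3-[(2R,3S,4S,5S,6S,7S,8R)-9-(tert-butyldimethylsilyloxy)-3-hydroxy-2-[(Z)-2-iodoprop-1-enyl]-7-(methoxymethoxy)-4,6,8-trimethyl-5-(triethylsilyloxy)nonanoyl]oxazolidin-2-one | CC(C)(C)[Si](C)(C)OC[C@@H](C)[C@H](OCOC)[C@H](C)[C@@H](O[Si](CC)(CC)CC)[C@@H](C)[C@H](O)[C@@H](/C=C(/C)I)C(=O)N1[C@H](Cc2ccccc2)COC1=O | intermediate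
35 | desilylated 3,5,9-trihydroxy imide from 34 | OC[C@@H](C)[C@H](OCOC)[C@H](C)[C@@H](O)[C@@H](C)[C@H](O)[C@@H](/C=C(/C)I)C(=O)N1[C@H](Cc2ccccc2)COC1=O | intermediate
36 | (3R,4S,5S,6S)-4-hydroxy-6-[(2S,3S,4R)-5-hydroxy-3-(methoxymethoxy)-4-methylpentan-2-yl]-3-[(Z)-2-iodoprop-1-enyl]-5-methyloxan-2-one | OC[C@@H](C)[C@H](OCOC)[C@H](C)[C@H]1OC(=O)[C@H](/C=C(/C)I)[C@@H](O)[C@@H]1C | intermediate
37 | (2S,3R,4S)-4-[(2S,3S,4S,5R)-4-hydroxy-5-[(Z)-2-iodoprop-1-enyl]-3-methyl-6-oxooxan-2-yl]-3-(methoxymethoxy)-2-methylpentanal | O=C[C@@H](C)[C@H](OCOC)[C@H](C)[C@H]1OC(=O)[C@H](/C=C(/C)I)[C@@H](O)[C@@H]1C | intermediate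
38 | (3R,4S,5S,6S)-4-hydroxy-6-[(2S,3S,4R,5R,6R)-5-hydroxy-3-(methoxymethoxy)-4,6-dimethyloct-7-en-2-yl]-3-[(Z)-2-iodoprop-1-enyl]-5-methyloxan-2-one (fragment D; 20R,21R,22R,23S,24S,25S,26S,27S,28R) | C=C[C@@H](C)[C@@H](O)[C@@H](C)[C@H](OCOC)[C@H](C)[C@H]1OC(=O)[C@H](/C=C(/C)I)[C@@H](O)[C@@H]1C | intermediate
39 | seco aldehyde: (2Z,4E,6R,7R,8R,9S,10S)-N-(5-formyl-1,4,6,8-tetramethoxy-7-methylnaphthalen-2-yl)-7-hydroxy-10-[(2S,3S,4S,5R)-4-hydroxy-5-[(Z)-2-iodoprop-1-enyl]-3-methyl-6-oxooxan-2-yl]-9-(methoxymethoxy)-2,6,8-trimethylundeca-2,4-dienamide | C/C(=C/C=C/[C@@H](C)[C@@H](O)[C@@H](C)[C@H](OCOC)[C@H](C)[C@H]1OC(=O)[C@H](/C=C(/C)I)[C@@H](O)[C@@H]1C)C(=O)Nc1cc(OC)c2c(C=O)c(OC)c(C)c(OC)c2c1OC | intermediate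
40 | macrocyclic C11 carbinol: 11-hydroxy-1,4,6,8-tetramethoxynaphthalene form of the target with 23-O-methoxymethyl (C11 epimers) | C/C1=C/C=C/[C@@H](C)[C@@H](O)[C@@H](C)[C@H](OCOC)[C@H](C)[C@H]2OC(=O)[C@H](/C=C(/C)C(O)c3c(OC)c(C)c(OC)c4c(OC)c(NC1=O)cc(OC)c34)[C@@H](O)[C@@H]2C | intermediate
41 | macrocyclic aryl ketone: 1,4,6,8-tetramethoxynaphthalene form of the target with 23-O-methoxymethyl | C/C1=C/C=C/[C@@H](C)[C@@H](O)[C@@H](C)[C@H](OCOC)[C@H](C)[C@H]2OC(=O)[C@H](/C=C(/C)C(=O)c3c(OC)c(C)c(OC)c4c(OC)c(NC1=O)cc(OC)c34)[C@@H](O)[C@@H]2C | intermediate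
42 | 6,8-di-O-methyl-23-O-(methoxymethyl) ether of the target quinone | C/C1=C/C=C/[C@@H](C)[C@@H](O)[C@@H](C)[C@H](OCOC)[C@H](C)[C@H]2OC(=O)[C@H](/C=C(/C)C(=O)c3c(OC)c(C)c(OC)c4c3C(=O)C=C(NC1=O)C4=O)[C@@H](O)[C@@H]2C | intermediate
43 | CNP0507423.4: 25,34a-lactone naphthoquinone ansamycin (12Z,16Z,18E; 20R,21R,22R,23S,24S,25R,26S,27S,28R) | C/C1=C/C=C/[C@@H](C)[C@@H](O)[C@@H](C)[C@H](O)[C@H](C)[C@H]2OC(=O)[C@H](/C=C(/C)C(=O)c3c(O)c(C)c(O)c4c3C(=O)C=C(NC1=O)C4=O)[C@@H](O)[C@@H]2C | target

**Totals and risk**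

Total step count: 28. Longest linear sequence: 17 steps (22 → 43, steps 12–28).

Three steps most likely to fail:

Step 25, the Nozaki–Hiyama–Kishi macrocyclization (a peri- and ortho-flanked, electron-rich aldehyde and a 23-membered ring). The fallback moves the ring closure to the N–aryl bond. It sets out from 38 and uses bromo aldehyde 9 in place of 14: an intermolecular Nozaki–Hiyama–Kishi coupling (CrCl2, catalytic NiCl2, DMSO; the aryl bromide is inert) gives the open-chain aryl carbinol F1. Cross-metathesis of F1 with an excess of the small amide 13 (second-generation Hoveyda–Grubbs catalyst) gives the primary dienamide F2. Intramolecular Goldberg amidation (CuI, trans-N,N'-dimethylcyclohexane-1,2-diamine, K2CO3, toluene, 100 °C, high dilution) then closes the macrolactam and comes back to the route at 40. The main risk of this fallback is the β-hydroxy lactone under hot carbonate.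

Step 24, the intermolecular diene–ene cross-metathesis (homodimerization, catalyst sequestration by the diene, E/Z erosion). The fallback reverses the order of the two unions. It sets out from 38, which is coupled with 14 first by an intermolecular Nozaki–Hiyama–Kishi reaction to the open-chain allylic carbinol F3. The C18=C19 bond is then formed by ring-closing diene–ene metathesis at 1 mM (second-generation Hoveyda–Grubbs catalyst, toluene, 60 °C), which benefits from intramolecularity and comes back to the route at 40.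

Step 23, the late, mismatched (anti-Felkin) crotylboration next to a base-sensitive β-hydroxy lactone. The fallback sets out from primary alcohol 36, bypasses aldehyde 37, and comes back to the route at 38. It uses iridium-catalysed transfer-hydrogenative anti-crotylation (Krische type) with but-3-en-2-yl acetate: [Ir(cod)Cl]2, 4-cyano-3-nitrobenzoic acid, the SEGPHOS enantiomer matched to the 21R carbinol, K3PO4, THF, 60 °C. The anti,anti triad is then under catalyst control and no discrete epimerizable aldehyde is handled; the open question is whether the alkenyl iodide survives the low-valent iridium. No compound outside the list is formed (F0).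

Further compounds
F1 | step 25 | open-chain aryl carbinol from 38 and 9 (C11–C12 bond formed; aryl bromide and terminal vinyl retained; C11 epimers) | C=C[C@@H](C)[C@@H](O)[C@@H](C)[C@H](OCOC)[C@H](C)[C@H]1OC(=O)[C@H](/C=C(/C)C(O)c2c(OC)c(C)c(OC)c3c(OC)c(Br)cc(OC)c23)[C@@H](O)[C@@H]1C
F2 | step 25 | primary (2Z,4E)-dienamide from cross-metathesis of F1 with 13 | NC(=O)/C(C)=C\C=C\[C@@H](C)[C@@H](O)[C@@H](C)[C@H](OCOC)[C@H](C)[C@H]1OC(=O)[C@H](/C=C(/C)C(O)c2c(OC)c(C)c(OC)c3c(OC)c(Br)cc(OC)c23)[C@@H](O)[C@@H]1C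
F3 | step 24 | open-chain allylic carbinol from 38 and 14 (C11–C12 bond formed; both terminal vinyl groups retained; C11 epimers) | C=C[C@@H](C)[C@@H](O)[C@@H](C)[C@H](OCOC)[C@H](C)[C@H]1OC(=O)[C@H](/C=C(/C)C(O)c2c(OC)c(C)c(OC)c3c(OC)c(NC(=O)/C(C)=C\C=C)cc(OC)c23)[C@@H](O)[C@@H]1C
F0 | step 23 | none | none
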